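All runs stem from a simulated flask from invented constants.

If the target peak stops growing once the starting material peak has vanished, you can read the flask as a fork.

the same everywhere: starting material 0.10 M
- delta: partner 0.070 M; protic impurity 0.10 M; temperature 70 °C; the very flask that is asked about, followed so far
- epsilon: partner 0.070 M; protic impurity 0.067 M; temperature 55 °C; run made earlier
- flask: partner 0.0700 M; protic impurity 0.100 M; temperature 70 °C; time 2.0 h

| run | time / min | target / % | starting material / % |
|---|---|---|---|
| delta | 25.0 | 25.3 | 3.8 |
| delta | 50.0 | 27.1 | 0.2 |
| delta | 80.0 | 27.2 | 0 |
| delta | 90.0 | 25.3 | 0 |
| delta | 120 | 25.4 | 0 |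
| epsilon | 8.00 | 5.1 | 68.6 |
| epsilon | 20.0 | 12.0 | 46.0 |
| epsilon | 40.0 | 20.6 | 26.2 |
| epsilon | 60.0 | 22.7 | 13.2 |
| epsilon | 80.0 | 23.8 | 5.4 |

(readings scatter by 1 percentage point)

- north-east: change nothing and wait 1.0 h more
- south: at 2.0 h take out 90 % of the target then present, then wait 1.0 h
- west: at 2.0 h add partner, 50.0 % of the amount charged, then wait 1.0 h
- north-west: at 2.0 h raise the temperature by 25 K, then wait 1.0 h

- what is taken out of target is counted as made
- the numbers in the tables scatter with a standard deviation of 1 percentage point
- additions bring no volume worth counting

- target, in percent of the starting material first charged, at 2.0 h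
- what to do for the largest gain in target; "none" if nothing gains more than 2 percentage points (north-east / south / west / north-west / none)
- target present, with what was taken out counted in, in percent of the starting material first charged, after south
- target present, with what was taken out counted in, in percent of the starting material first charged, after north-west

In delta, starting material reads 0.2 % at 50.0 min, which lies inside the scatter of zero. Target then stays flat within that scatter up to 120 min. So follow one molecule of starting material: it either ends as target or is lost.

The mean of the delta target readings from 50.0 min on is 26.2 %. Call this the fork share, the chance that one molecule of starting material ends as target. As odds, delta loses 2.81 molecules per molecule of target.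

Epsilon gives 25.2 % of the starting material used by its last reading. But it is colder, at 55 °C, and has 0.670 equivalents of protic impurity, so these two runs can't part the two changes.

My reckoning for delta is 26.2 % at 2.0 h. Each option acts when starting material reads 0 %, so I choose none and keep south and north-west at 26.2 %.

The forecast gives 26 %, none, 26 % and 25.5 %, on this ground: “With no starting material left, extra partner or more time gives nothing”.

The flask gives 26.2 %, the choice is none, and south and north-west stand at 26.2 % and 26.2 %.

    starting material + target → side product (k = 0.0160 L mol⁻¹ s⁻¹, Ea = 79.0 kJ mol⁻¹)
    partner + intermediate → target (k = 0.280 L mol⁻¹ s⁻¹, Ea = 64.0 kJ mol⁻¹)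
    2 intermediate → homo product (k = 0.0260 L mol⁻¹ s⁻¹, Ea = 64.0 kJ mol⁻¹)
    starting material + protic impurity → quenched substrate (k = 0.0240 L mol⁻¹ s⁻¹, Ea = 59.0 kJ mol⁻¹)
    starting material → intermediate (k = 9.10 × 10⁻⁴ s⁻¹, Ea = 91.0 kJ mol⁻¹)
    (constants at 70 °C)

At 0.0536 h in this flask, starting material goes to quenched substrate 1.9 times as fast as to intermediate. At 2.00 h this flask holds 0 % starting material and 52 % of its partner charge, and starting material is the limiting reagent, the first charge to run out.

Now take the neighbour with 0.250 equiv of protic impurity, a quarter of this flask's. If the odds follow the impurity in proportion, its fork share is 58.7 %. The computed neighbour holds 38.3 % target, 20 percentage points below that reckoning, so in that neighbour the odds did not follow the impurity in proportion. It also holds 40.9 % side product, counted as two in every percentage, and 19.8 % quenched substrate.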